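**Plan**
- Retrosynthesis: the five benzyl ethers and the chelated 5-O-methyl group of the genkwanin half are put back first. Ring F (O1, C2, C3, C4 of the luteolin half) is then cut at C4a–C4, C4–C3 and O1–C2 into a ring D ortho-iodophenol, CO and 3,4-bis(benzyloxy)phenylacetylene.
- Ring C of the genkwanin half is cut at O1–C2 and C2–C3 (Baker–Venkataraman) to a 2-hydroxydeoxybenzoin. This is cut at the ring A aryl–carbonyl bond into an ortho-lithiated 3,5-dimethoxyphenyl acetal and the ring D arylacetic Weinreb amide.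
- Forward order: side-chain homologation on ring D, deoxybenzoin, ring C, iodination, ring F (last ring), global ether cleavage.
- Enabling feature: ring D (the benzo ring of the luteolin half) has its only free phenol on the carbon para to the inter-flavone bond, with iodine on the adjacent carbon. Ring F can therefore fuse only across that O–C/C–I pair, which puts the genkwanin unit at C6 and not C8.
- Stereochemistry: the target has no stereocentre, so nothing has to be set.

Key step: step 13

Remark: the inter-flavone biaryl axis has no configuration in the target structure; it is treated as undefined (racemic if rotation is slow) and is not controlled. The tetrahydropyranyl acetals are racemic and are removed before the end.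

**Route**

Step 1
Reactants: 1 2,4,6-trihydroxybenzaldehyde
Product: 2 2,6-dihydroxy-4-(methoxymethoxy)benzaldehyde
Conditions: MOMCl (1.0 equiv), i-Pr2NEt (1.1 equiv), THF, 0 °C
Reagents that add atoms: chloromethyl methyl ether, COCCl
Why: Williamson-type O-alkylation in which the 4-hydroxyl, para to the formyl group and not hydrogen-bonded to it, is the most acidic and most accessible, so one equivalent of MOMCl should take it first (the bis-ether being the separable by-product).

Step 2
Reactants: 2 2,6-dihydroxy-4-(methoxymethoxy)benzaldehyde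
Product: 3 2,6-bis(benzyloxy)-4-(methoxymethoxy)benzaldehyde
Conditions: BnBr (2.5 equiv), K2CO3, DMF, 60 °C
Reagents that add atoms: benzyl bromide, BrCc1ccccc1
Why: Williamson etherification of the two remaining ortho-hydroxyls, which need warm DMF because of chelation to the aldehyde, under basic conditions that leave the MOM acetal intact.

Step 3
Reactants: 3 2,6-bis(benzyloxy)-4-(methoxymethoxy)benzaldehyde
Product: 4 1,3-bis(benzyloxy)-2-ethenyl-5-(methoxymethoxy)benzene
Conditions: Ph3PCH3Br, KOt-Bu, THF, 0 °C to rt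
Reagents that add atoms: methyltriphenylphosphonium bromide, C[P+](c1ccccc1)(c1ccccc1)c1ccccc1.[Br-]
Why: Wittig methylenation with the small, unstabilised ylide is reliable for non-enolisable, di-ortho-substituted benzaldehydes.

Step 4
Reactants: 4 1,3-bis(benzyloxy)-2-ethenyl-5-(methoxymethoxy)benzene
Product: 5 2-[2,6-bis(benzyloxy)-4-(methoxymethoxy)phenyl]ethan-1-ol
Conditions: 9-BBN, THF, rt; then aq. NaOH, H2O2, 0 °C to rt
Reagents that add atoms: hydrogen peroxide, OO
Why: Hydroboration–oxidation with the bulky 9-borabicyclo[3.3.1]nonane places boron on the terminal carbon of the styrene, so the anti-Markovnikov primary alcohol should result.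

Step 5
Reactants: 5 2-[2,6-bis(benzyloxy)-4-(methoxymethoxy)phenyl]ethan-1-ol
Product: 6 [2,6-bis(benzyloxy)-4-(methoxymethoxy)phenyl]acetic acid
Conditions: TEMPO (cat.), PhI(OAc)2 (2.2 equiv), MeCN/H2O, rt
Reagents that add atoms: water, O
Why: Oxoammonium-mediated oxidation of the primary alcohol through the aldehyde hydrate to the acid is chlorine-free, so the very electron-rich ring should not be halogenated, and the acetal should tolerate the weakly acidic medium.

Step 6
Reactants: 6 [2,6-bis(benzyloxy)-4-(methoxymethoxy)phenyl]acetic acid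
Product: 8 2-[2,6-bis(benzyloxy)-4-(methoxymethoxy)phenyl]-N-methoxy-N-methylacetamide, via acyl imidazolide 7 (not isolated)
Conditions: 1,1'-carbonyldiimidazole, CH2Cl2, rt; then MeNH(OMe)·HCl, rt
Reagents that add atoms: N,O-dimethylhydroxylamine hydrochloride, CNOC.Cl
Why: Amide formation through the acyl imidazolide is a standard, neutral way to a Weinreb amide and needs no acid chloride that could endanger the acetal.

Step 7
Reactants: 9 3,5-dimethoxyphenol
Product: 10 2-(3,5-dimethoxyphenoxy)oxane (racemic)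
Conditions: 3,4-dihydro-2H-pyran, PPTS (cat.), CH2Cl2, rt
Reagents that add atoms: 3,4-dihydro-2H-pyran, C1=COCCC1
Why: Acid-catalysed addition of the phenol to the enol ether gives the tetrahydropyranyl acetal, which both protects the phenol and directs ortho-lithiation.

Step 8
Reactants: 10 2-(3,5-dimethoxyphenoxy)oxane, 8 2-[2,6-bis(benzyloxy)-4-(methoxymethoxy)phenyl]-N-methoxy-N-methylacetamide
Product: 13 2-[2,6-bis(benzyloxy)-4-(methoxymethoxy)phenyl]-1-(2-hydroxy-4,6-dimethoxyphenyl)ethan-1-one, via aryllithium 11 (not isolated), via tetrahydropyranyl ketone 12 (not isolated)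
Conditions: 10 (1.4 equiv), n-BuLi, THF, 0 °C to rt; 8, −78 to 0 °C; cold 1 M aq. HCl quench; then PPTS (cat.), MeOH, rt
Reagents that add atoms: none
Why: Directed ortho-metalation should place lithium on the ring A carbon flanked by the acetal oxygen and a methoxy group, the Weinreb ketone synthesis stops at the ketone because the N-methoxy chelate lasts until the quench, and PPTS in methanol should cleave only the tetrahydropyranyl acetal, which is far more acid-labile than the aryl MOM ether.

Step 9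
Reactants: 13 2-[2,6-bis(benzyloxy)-4-(methoxymethoxy)phenyl]-1-(2-hydroxy-4,6-dimethoxyphenyl)ethan-1-one, 14 4-(benzyloxy)benzoyl chloride
Product: 15 2-{[2,6-bis(benzyloxy)-4-(methoxymethoxy)phenyl]acetyl}-3,5-dimethoxyphenyl 4-(benzyloxy)benzoate
Conditions: Et3N, DMAP (cat.), CH2Cl2, 0 °C to rt
Reagents that add atoms: none
Why: DMAP-catalysed O-acylation of the chelated phenol gives the aryl ester needed for intramolecular acyl transfer, which avoids a direct C-aroylation at the crowded benzylic carbon.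

Step 10
Reactants: 15 2-{[2,6-bis(benzyloxy)-4-(methoxymethoxy)phenyl]acetyl}-3,5-dimethoxyphenyl 4-(benzyloxy)benzoate
Product: 17 2-[4-(benzyloxy)phenyl]-3-[2,6-bis(benzyloxy)-4-hydroxyphenyl]-5,7-dimethoxy-4H-chromen-4-one, via triaryl 1,3-diketone 16 (not isolated)
Conditions: LiN(SiMe3)2 (3 equiv), THF, −78 to 0 °C; aq. HCl work-up; then conc. HCl, MeOH/THF, 50 °C
Reagents that add atoms: none
Why: Baker–Venkataraman rearrangement, in which the ketone enolate attacks the neighbouring aryl ester through a six-membered transition state, gives diketone 16, and warm methanolic HCl then closes ring C by cyclodehydration and cleaves the ring D MOM acetal while leaving the benzyl ethers alone.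

Step 11
Reactants: 17 2-[4-(benzyloxy)phenyl]-3-[2,6-bis(benzyloxy)-4-hydroxyphenyl]-5,7-dimethoxy-4H-chromen-4-one
Product: 18 2-[4-(benzyloxy)phenyl]-3-[2,6-bis(benzyloxy)-4-hydroxy-3-iodophenyl]-5,7-dimethoxy-4H-chromen-4-one
Conditions: I2 (1.05 equiv), NaHCO3, THF/H2O, 0 °C
Reagents that add atoms: iodine, II
Why: Electrophilic iodination through the phenoxide goes ortho to the only free phenol, the two ortho positions being equivalent and the only open sites of ring D, while ring A has no free phenol and is deactivated by the chromone carbonyl, and one equivalent of iodine limits di-iodination.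

Step 12
Reactants: 19 3,4-bis(benzyloxy)benzaldehyde
Product: 20 1,2-bis(benzyloxy)-4-ethynylbenzene
Conditions: dimethyl (1-diazo-2-oxopropyl)phosphonate, K2CO3, MeOH/THF, rt
Reagents that add atoms: dimethyl (1-diazo-2-oxopropyl)phosphonate, COP(=O)(OC)C(=[N+]=[N-])C(C)=O
Why: Ohira–Bestmann homologation (Seyferth–Gilbert type) turns a non-enolisable aryl aldehyde into the terminal alkyne under mild base that does not touch the benzyl ethers.

Step 13
Reactants: 18 2-[4-(benzyloxy)phenyl]-3-[2,6-bis(benzyloxy)-4-hydroxy-3-iodophenyl]-5,7-dimethoxy-4H-chromen-4-one, 20 1,2-bis(benzyloxy)-4-ethynylbenzene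
Product: 23 2-[4-(benzyloxy)phenyl]-3-{5,7-bis(benzyloxy)-2-[3,4-bis(benzyloxy)phenyl]-4-oxo-4H-chromen-6-yl}-5,7-dimethoxy-4H-chromen-4-one, via ynone 21 (not isolated), via enaminone 22 (not isolated)
Conditions: PdCl2(PPh3)2 (5 mol %), CO (10 bar), Et2NH/DMF (1:1), 90 °C
Reagents that add atoms: carbon monoxide, [C-]#[O+]
Why: PdCl2(PPh3)2 is reduced in the flask to zerovalent palladium, which inserts into the C–I bond of 18; CO insertion gives the aroylpalladium iodide (divalent palladium), and copper-free coupling with the amine-deprotonated alkyne 20 followed by reductive elimination gives ynone 21. Diethylamine then adds to 21 in conjugate fashion to give enaminone 22, and the neighbouring phenol displaces the amine from the β-carbon by addition–elimination. The closest known reaction type is the palladium-catalysed carbonylative Sonogashira annulation of ortho-iodophenols with terminal alkynes to flavones. Ring F closes in the 6-endo mode (6-endo-dig with respect to the ynone, carried out as a 6-endo-trig addition–elimination on 22), and no stereocentre is formed. The step needs carbonylative over direct coupling, flavone over aurone and C6 over C8 attachment: CO pressure, the absence of copper and CO insertion ahead of the crowded C–C bond formation favour the first, the secondary-amine path through 22 secures 6-endo over 5-exo closure, and the third is fixed in 18 because only the oxygen para to the inter-flavone bond is free and has the iodine next to it, the other two ring D oxygens being benzyl ethers.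

Step 14
Reactants: 23 2-[4-(benzyloxy)phenyl]-3-{5,7-bis(benzyloxy)-2-[3,4-bis(benzyloxy)phenyl]-4-oxo-4H-chromen-6-yl}-5,7-dimethoxy-4H-chromen-4-one
Product: 24 3-[2-(3,4-dihydroxyphenyl)-5,7-dihydroxy-4-oxo-4H-chromen-6-yl]-5-hydroxy-2-(4-hydroxyphenyl)-7-methoxy-4H-chromen-4-one (CNP0200311.0)
Conditions: BCl3 (excess), pentamethylbenzene, CH2Cl2, −78 °C to rt
Reagents that add atoms: none
Why: Lewis-acid ether cleavage in which BCl3 removes the aryl benzyl ethers at low temperature with pentamethylbenzene trapping the benzyl cations, and on warming cleaves only the methyl ether chelated to the C4 carbonyl of the genkwanin half, the non-chelated 7-O-methyl group being resistant to BCl3.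

**Compound list**

1 | 2,4,6-trihydroxybenzaldehyde | O=Cc1c(O)cc(O)cc1O | starting material
2 | 2,6-dihydroxy-4-(methoxymethoxy)benzaldehyde | COCOc1cc(O)c(C=O)c(O)c1 | intermediate
3 | 2,6-bis(benzyloxy)-4-(methoxymethoxy)benzaldehyde | COCOc1cc(OCc2ccccc2)c(C=O)c(OCc2ccccc2)c1 | intermediate
4 | 1,3-bis(benzyloxy)-2-ethenyl-5-(methoxymethoxy)benzene | COCOc1cc(OCc2ccccc2)c(C=C)c(OCc2ccccc2)c1 | intermediate
5 | 2-[2,6-bis(benzyloxy)-4-(methoxymethoxy)phenyl]ethan-1-ol | COCOc1cc(OCc2ccccc2)c(CCO)c(OCc2ccccc2)c1 | intermediate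
6 | [2,6-bis(benzyloxy)-4-(methoxymethoxy)phenyl]acetic acid | COCOc1cc(OCc2ccccc2)c(CC(=O)O)c(OCc2ccccc2)c1 | intermediate
7 | 2-[2,6-bis(benzyloxy)-4-(methoxymethoxy)phenyl]-1-(1H-imidazol-1-yl)ethan-1-one | COCOc1cc(OCc2ccccc2)c(CC(=O)n2ccnc2)c(OCc2ccccc2)c1 | intermediate
8 | 2-[2,6-bis(benzyloxy)-4-(methoxymethoxy)phenyl]-N-methoxy-N-methylacetamide | COCOc1cc(OCc2ccccc2)c(CC(=O)N(C)OC)c(OCc2ccccc2)c1 | intermediate
9 | 3,5-dimethoxyphenol | COc1cc(O)cc(OC)c1 | starting material
10 | 2-(3,5-dimethoxyphenoxy)oxane (racemic) | COc1cc(OC)cc(OC2CCCCO2)c1 | intermediate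
11 | [2,4-dimethoxy-6-(oxan-2-yloxy)phenyl]lithium | COc1cc(OC)c([Li])c(OC2CCCCO2)c1 | intermediate
12 | 2-[2,6-bis(benzyloxy)-4-(methoxymethoxy)phenyl]-1-[2,4-dimethoxy-6-(oxan-2-yloxy)phenyl]ethan-1-one (racemic) | COc1cc(OC)c(C(=O)Cc2c(OCc3ccccc3)cc(OCOC)cc2OCc2ccccc2)c(OC2CCCCO2)c1 | intermediate
13 | 2-[2,6-bis(benzyloxy)-4-(methoxymethoxy)phenyl]-1-(2-hydroxy-4,6-dimethoxyphenyl)ethan-1-one | COc1cc(O)c(C(=O)Cc2c(OCc3ccccc3)cc(OCOC)cc2OCc2ccccc2)c(OC)c1 | intermediate
14 | 4-(benzyloxy)benzoyl chloride | O=C(Cl)c1ccc(OCc2ccccc2)cc1 | starting material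
15 | 2-{[2,6-bis(benzyloxy)-4-(methoxymethoxy)phenyl]acetyl}-3,5-dimethoxyphenyl 4-(benzyloxy)benzoate | COc1cc(OC)c(C(=O)Cc2c(OCc3ccccc3)cc(OCOC)cc2OCc2ccccc2)c(OC(=O)c2ccc(OCc3ccccc3)cc2)c1 | intermediate
16 | 2-[2,6-bis(benzyloxy)-4-(methoxymethoxy)phenyl]-3-[4-(benzyloxy)phenyl]-1-(2-hydroxy-4,6-dimethoxyphenyl)propane-1,3-dione (racemic, enolisable) | COc1cc(O)c(C(=O)C(C(=O)c2ccc(OCc3ccccc3)cc2)c2c(OCc3ccccc3)cc(OCOC)cc2OCc2ccccc2)c(OC)c1 | intermediate
17 | 2-[4-(benzyloxy)phenyl]-3-[2,6-bis(benzyloxy)-4-hydroxyphenyl]-5,7-dimethoxy-4H-chromen-4-one | COc1cc(OC)c2c(=O)c(-c3c(OCc4ccccc4)cc(O)cc3OCc3ccccc3)c(-c3ccc(OCc4ccccc4)cc3)oc2c1 | intermediate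
18 | 2-[4-(benzyloxy)phenyl]-3-[2,6-bis(benzyloxy)-4-hydroxy-3-iodophenyl]-5,7-dimethoxy-4H-chromen-4-one | COc1cc(OC)c2c(=O)c(-c3c(OCc4ccccc4)cc(O)c(I)c3OCc3ccccc3)c(-c3ccc(OCc4ccccc4)cc3)oc2c1 | intermediate
19 | 3,4-bis(benzyloxy)benzaldehyde | O=Cc1ccc(OCc2ccccc2)c(OCc2ccccc2)c1 | starting material
20 | 1,2-bis(benzyloxy)-4-ethynylbenzene | C#Cc1ccc(OCc2ccccc2)c(OCc2ccccc2)c1 | intermediate
21 | 2-[4-(benzyloxy)phenyl]-3-{2,6-bis(benzyloxy)-3-[3-(3,4-bis(benzyloxy)phenyl)prop-2-ynoyl]-4-hydroxyphenyl}-5,7-dimethoxy-4H-chromen-4-one | COc1cc(OC)c2c(=O)c(-c3c(OCc4ccccc4)cc(O)c(C(=O)C#Cc4ccc(OCc5ccccc5)c(OCc5ccccc5)c4)c3OCc3ccccc3)c(-c3ccc(OCc4ccccc4)cc3)oc2c1 | intermediate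
22 | 2-[4-(benzyloxy)phenyl]-3-{2,6-bis(benzyloxy)-3-[(2E)-3-[3,4-bis(benzyloxy)phenyl]-3-(diethylamino)prop-2-enoyl]-4-hydroxyphenyl}-5,7-dimethoxy-4H-chromen-4-one | COc1cc(OC)c2c(=O)c(-c3c(OCc4ccccc4)cc(O)c(C(=O)/C=C(/N(CC)CC)c4ccc(OCc5ccccc5)c(OCc5ccccc5)c4)c3OCc3ccccc3)c(-c3ccc(OCc4ccccc4)cc3)oc2c1 | intermediate
23 | 2-[4-(benzyloxy)phenyl]-3-{5,7-bis(benzyloxy)-2-[3,4-bis(benzyloxy)phenyl]-4-oxo-4H-chromen-6-yl}-5,7-dimethoxy-4H-chromen-4-one | COc1cc(OC)c2c(=O)c(-c3c(OCc4ccccc4)cc4oc(-c5ccc(OCc6ccccc6)c(OCc6ccccc6)c5)cc(=O)c4c3OCc3ccccc3)c(-c3ccc(OCc4ccccc4)cc3)oc2c1 | intermediate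
24 | 3-[2-(3,4-dihydroxyphenyl)-5,7-dihydroxy-4-oxo-4H-chromen-6-yl]-5-hydroxy-2-(4-hydroxyphenyl)-7-methoxy-4H-chromen-4-one (CNP0200311.0) | COc1cc(O)c2c(=O)c(-c3c(O)cc4oc(-c5ccc(O)c(O)c5)cc(=O)c4c3O)c(-c3ccc(O)cc3)oc2c1 | target

**Step count and risks**

Total step count: 14. Longest linear sequence: 12 (steps 1–6, 8–11, 13, 14).

Steps most likely to fail:

1. Step 13 (key step). The arylpalladium species may be captured by the alkyne before CO inserts, giving direct coupling and closure to a benzofuran. Ynone 21 may also close 5-exo to an aurone, and slow oxidative addition at the electron-rich, doubly flanked C–I bond leaves time for alkyne homocoupling. Fallback: from 18, Stille coupling with tributyl(1-ethoxyvinyl)stannane (Pd(PPh3)4, toluene, 100 °C) would give the enol ether F1, hydrolysed with 1 M HCl in THF to the ortho-hydroxyacetophenone F2. Claisen–Schmidt condensation of F2 with aldehyde 19 (KOH, EtOH/THF, rt) would give the 2'-hydroxychalcone F3. I2 (cat.) in DMSO at 120 °C would then cyclise and dehydrogenate F3 to 23, where the route is rejoined.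

2. Step 8. Proton transfer from the benzylic α-methylene of amide 8 to the hindered aryllithium 11 may outrun addition to the amide carbonyl, returning 10 and unreacted amide. Fallback: from 5, Dess–Martin oxidation (NaHCO3, CH2Cl2, rt) would give the arylacetaldehyde F4. Addition of aryllithium 11 at −78 °C, where attack on an aldehyde is much faster than proton transfer, would give the secondary alcohol F5. A second Dess–Martin oxidation would give ketone 12, which PPTS in methanol converts into 13, where the route is rejoined.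

3. Step 14. Benzyl cations released at seven Lewis-basic sites may re-alkylate the phloroglucinol-type rings at carbon, cleavage of the chelated methyl ether may stay incomplete, or forcing it may start to remove the 7-O-methyl group. Fallback: from 23, hydrogenolysis (H2, Pd/C, THF/MeOH, rt) would remove the five benzyl groups and give the 5,7-dimethyl ether F6. AlCl3 in MeCN at 60 °C would then cleave only the chelated 5-O-methyl group and give 24.

**Further compounds**

F1 | step 13 | 2-[4-(benzyloxy)phenyl]-3-[2,6-bis(benzyloxy)-3-(1-ethoxyethenyl)-4-hydroxyphenyl]-5,7-dimethoxy-4H-chromen-4-one | COc1cc(OC)c2c(=O)c(-c3c(OCc4ccccc4)cc(O)c(C(=C)OCC)c3OCc3ccccc3)c(-c3ccc(OCc4ccccc4)cc3)oc2c1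
F2 | step 13 | 3-[3-acetyl-2,6-bis(benzyloxy)-4-hydroxyphenyl]-2-[4-(benzyloxy)phenyl]-5,7-dimethoxy-4H-chromen-4-one | COc1cc(OC)c2c(=O)c(-c3c(OCc4ccccc4)cc(O)c(C(C)=O)c3OCc3ccccc3)c(-c3ccc(OCc4ccccc4)cc3)oc2c1
F3 | step 13 | 2-[4-(benzyloxy)phenyl]-3-{2,6-bis(benzyloxy)-3-[(2E)-3-[3,4-bis(benzyloxy)phenyl]prop-2-enoyl]-4-hydroxyphenyl}-5,7-dimethoxy-4H-chromen-4-one | COc1cc(OC)c2c(=O)c(-c3c(OCc4ccccc4)cc(O)c(C(=O)/C=C/c4ccc(OCc5ccccc5)c(OCc5ccccc5)c4)c3OCc3ccccc3)c(-c3ccc(OCc4ccccc4)cc3)oc2c1
F4 | step 8 | [2,6-bis(benzyloxy)-4-(methoxymethoxy)phenyl]acetaldehyde | COCOc1cc(OCc2ccccc2)c(CC=O)c(OCc2ccccc2)c1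
F5 | step 8 | 2-[2,6-bis(benzyloxy)-4-(methoxymethoxy)phenyl]-1-[2,4-dimethoxy-6-(oxan-2-yloxy)phenyl]ethan-1-ol (mixture of diastereomers) | COc1cc(OC)c(C(O)Cc2c(OCc3ccccc3)cc(OCOC)cc2OCc2ccccc2)c(OC2CCCCO2)c1
F6 | step 14 | 3-[2-(3,4-dihydroxyphenyl)-5,7-dihydroxy-4-oxo-4H-chromen-6-yl]-2-(4-hydroxyphenyl)-5,7-dimethoxy-4H-chromen-4-one | COc1cc(OC)c2c(=O)c(-c3c(O)cc4oc(-c5ccc(O)c(O)c5)cc(=O)c4c3O)c(-c3ccc(O)cc3)oc2c1
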